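## The problem

The target 25 is a 3,3''-linked biflavanone in which a 7,4'-dihydroxyflavanone and a 5,7,4'-trihydroxyflavanone are joined by one bond between their C3 carbons, so that apart from the 5''-hydroxyl the molecule is C2-symmetric. The four stereocentres C2, C3, C3'' and C2'' are contiguous (2S,3R,3''R,2''S), and in each pyranone ring the 2-aryl group is trans to the 3-substituent. The skeletal tasks are the crowded C3–C3'' bond between two tertiary carbons and the attachment of two different acyl-arene rings (A and A'') to the ends of an otherwise symmetric four-carbon core. C3 and C3'' are α to ketones and, once the pyranones exist, stand next to carbons that carry a phenoxide leaving group, so base epimerises them or opens the rings by retro-oxa-Michael reaction; they must be set early and then kept away from base. C2 and C2'' can be left to the end, because a chair-like closure next to the fixed neighbours should give the trans (diequatorial) relation. Further fragile features are the five phenols (oxidants), the 1,4-diketone of any open-chain precursor (Paal–Knorr furan formation under acid) and the benzylic C2–O1 bonds (hydrogenolysis). The feature that opens the route is that C2 and C2'' are benzylic to 4-oxygenated B rings and lie six atoms from the ortho-oxygens of rings A and A'' (O1 and O1''), so each O1–C2 bond can be made by oxidising a benzylic C–H bond of a 2,3-dibenzyl-1,4-diarylbutane-1,4-dione.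

## Retrosynthesis

**O–benzyl bonds (25 ⇒ 24).** The last disconnection removes only the five O-benzyl groups of 24. Benzyl is preferred to methyl (Lewis-acid demethylation endangers the pyranones) and to silyl or acyl groups (fluoride or base would open the rings and epimerise C3/C3''). On the B rings the benzyloxy group is also the donor that the key oxidation needs. The forward step must cleave five primary ArO–CH2Ph bonds faster than the two secondary benzylic C2–O1 ring bonds.

**O1–C2 and O1''–C2'' (24 ⇒ 22).** Both pyranones are opened at the benzylic C–O bond and C2/C2'' return to the CH2 level, giving the open-chain diketone 22 with the two ortho-hydroxyls free.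
- Against the neighbouring cuts: C2–C3 (aldol logic) passes through β-hydroxy ketones that cleave by retro-aldol reaction, and O1–C8a (aromatic substitution) needs base on an electron-rich arene. The chosen cut needs neither.
- Simplification: two rings and two of the four stereocentres are removed at once; 22 keeps only the (S,S) pair that becomes C3/C3''.
- Forward demands: a quinone oxidant must take hydride from exactly the two CH2 groups para to a benzyloxy group, the chelated phenols must capture the cations, and the fixed centres must place each new aryl group trans.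

**Unmasking the ring oxygens (22 ⇒ 20).** The two ortho O–benzyl bonds are restored, giving the hexabenzyl ether 20. Uniform benzyl protection keeps the arene building blocks simple. Acetal protection of these oxygens was rejected, since its acidic removal would expose the 1,4-diketone to Paal–Knorr cyclodehydration. The forward step relies on chelation-directed cleavage of a benzyl ether ortho to an aryl ketone by a boron trihalide at low temperature, once per ketone.

**C4–C4a (20 ⇒ 14 + 19).** The bond between the carbonyl carbon C4 and ring A is cut, giving thioester 14 and boronic acid 19. Addition of an aryllithium to an amide would here meet a ketone with an α-hydrogen on a stereocentre. The base-free palladium-catalysed, copper-mediated thioester–boronic acid coupling avoids this. 19 comes from 15 via 16 in two steps, and 14 from acid 13 in one.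

**C4''–C4a'' (13 ⇒ 9 + 11).** The other acyl–arene bond is cut, giving the C2-symmetric anhydride 9 and bromide 11 (lithiated to 12; 11 is the bromination product of 10). The two carbonyl groups of 9 are homotopic, so one addition of 12 can give only one keto acid and differentiates the two ends without any selectivity problem. The more hindered arene is placed here because an aryllithium tolerates the crowding and the resulting di-ortho-substituted ketone resists a second addition. The less hindered 19 is kept for the catalytic coupling.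

**C3–C3'' (9 ⇒ 8 ⇒ 6 ⇒ two molecules of 4 ⇒ 1 + 2).** Anhydride 9 is the dehydration product of diacid 8, whose central bond is cut into two identical halves, so that dimer 6 is traced back to two molecules of imide 4. An auxiliary-controlled oxidative enolate dimerisation of 4 makes the most hindered bond and both stereocentres in one step from a single building block, where a stepwise alkylation sequence needs several. 4 is one acylation from 1 and 2. The forward reactions must give the (S,S) dimer 6 and remove the auxiliaries without epimerisation.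

## Roads not taken

Alternative 1: The cut is the C3–C3'' bond alone, made at the outset by anodic one-electron oxidation of two molecules of p-coumaric acid A2. The phenoxyl radicals join at the carbons next to the carboxyl groups (the future C3 and C3''). Each carboxylate then adds to the quinone methide unit of the other half, giving the cis-fused dilactone (1S,2S,5S,6S)-2,6-bis(4-hydroxyphenyl)-3,7-dioxabicyclo[3.3.0]octane-4,8-dione A1.
- Merits: one protecting-group-free step from a commodity acid builds the central bond, fixes the relative configuration of four carbons through the bicycle and already places oxygen on the future C2 and C2''. In step economy up to the core this road is clearly better than the four steps that lead to 9.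
- Weak points: radical coupling gives A1 as a racemate, and coupling at ring positions competes, so the single enantiomer needs a resolution or an unproven chiral mediator.
- Each C2 oxygen of A1 belongs to the carboxyl of the other half. Both C2–O bonds must therefore be exchanged for bonds to O1/O1'' at benzylic centres whose configuration is then at stake.
- Turning the two lactone carbonyls into two different aryl ketones frees a benzylic alkoxide β to a carbonyl, which invites retro-aldol cleavage of C2–C3 or elimination.
- Comparison: the chosen plan spends more steps on the core. In return it takes the absolute configuration from a recoverable auxiliary, differentiates the ends through the homotopic carbonyls of 9, and raises C2 to the carbinol level only when O1 is in place to capture it.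

Alternative 2: The cuts are O1–C2 and C2–C3 in both halves (four bonds). They lead back to 2-[4-(benzyloxy)-2-hydroxyphenyl]-5-[2,4-bis(benzyloxy)-6-hydroxyphenyl]furan A4, a masked 1,4-diketone, and two molecules of 4-(benzyloxy)benzaldehyde A5. Under a chiral Brønsted acid each phenol would condense with A5 to an aryloxy-benzylic cation, which the adjacent furan β-carbon attacks (oxa-Pictet–Spengler). The product is the furan-bridged bis(4H-chromene) A3 with C2 and C2'' set.
- Merits: four bonds, two rings and two stereocentres arise from three achiral pieces under a catalyst. The furan cannot enolise, and A4 carries no stereocentre while the two different arenes are attached. In convergence and in catalytic control of C2/C2'' this road is better than the chosen one.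
- Weak points: C3 and C3'' are still furan carbons in A3. Unmasking the furan means oxidative ring opening, after which the C3=C3'' double bond can shift to C2=C3, which forms a flavone and erases C2.
- The following reduction must set C3 and C3'' relative to each other and to C2/C2'' with no evident control element.
- Phenol-derived oxocarbenium ions and furan β-positions are poor partners for an asymmetric oxa-Pictet–Spengler reaction, and the second closure occurs next to the first.
- Comparison: the chosen plan reverses the order. The hard C3/C3'' pair is set first by an auxiliary and then controls C2/C2''. The price is a longer linear sequence and a stoichiometric auxiliary.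

Alternative 3: The cuts are C2–C3 and C2''–C3'', with the rings left open. The bis(silyl enol ether) (1Z,3Z)-1-[4-(benzyloxy)-2-fluorophenyl]-4-[2,4-bis(benzyloxy)-6-fluorophenyl]-1,4-bis(trimethylsilyloxy)buta-1,3-diene A7 would add at both termini to A5 under a chiral Lewis base and SiCl4 (two-directional Mukaiyama aldol). The product is the bis-aldol (2R,3R)-2,3-bis{(S)-[4-(benzyloxy)phenyl](hydroxy)methyl}-1-[4-(benzyloxy)-2-fluorophenyl]-4-[2,4-bis(benzyloxy)-6-fluorophenyl]butane-1,4-dione A6. The pyranones would close later by displacement of the ortho-fluorides by the carbinol oxygens (O1–C8a bonds).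
- Merits: two C–C bonds and all four stereocentres come from one catalytic step. The unsymmetrical carbon skeleton of A7 is assembled before any stereocentre exists, which is simpler than steps 6–10 of the chosen route.
- Weak points: after the first aldol the remaining enol ether sits beside two new stereocentres. The second addition is then doubly diastereodifferentiating, and the C3/C3'' relation is left to substrate bias, not to the catalyst.
- A6 is a double β-hydroxy ketone. Ring closure on fluoroarenes deactivated by benzyloxy groups needs base and heat, the very conditions for retro-aldol cleavage, dehydration and epimerisation at C3/C3''.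
- Comparison: the chosen plan has no β-hydroxy ketone and no basic step once C3/C3'' exist, and it fixes their relation by auxiliary control. It pays with more steps.

Key step: step 12

Assumption: 3-[4-(benzyloxy)phenyl]propanoic acid (1) and 1,3,5-tris(benzyloxy)benzene (10) are taken as catalogue compounds; the two ring A oxygens that later become O1 and O1'' are carried as benzyl ethers until step 11.

## Route

Step 1
Reactants: 1 3-[4-(benzyloxy)phenyl]propanoic acid; 2 (4R)-4-(propan-2-yl)-1,3-oxazolidin-2-one
Product: 4 (4R)-3-{3-[4-(benzyloxy)phenyl]propanoyl}-4-(propan-2-yl)-1,3-oxazolidin-2-one, via mixed pivalic anhydride 3 (not isolated)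
Conditions: PivCl, Et3N, THF, −20 °C; then LiCl, 2, −20 °C → rt
Reagents that add atoms: none
Why: N-acylation of the oxazolidinone through a mixed anhydride; the hindered pivaloyl carbonyl steers attack to the arylpropanoyl carbonyl, and no stereocentre is touched.

Step 2
Reactants: 4 (4R)-3-{3-[4-(benzyloxy)phenyl]propanoyl}-4-(propan-2-yl)-1,3-oxazolidin-2-one (two molecules)
Product: 6 (4R,4'R)-3,3'-{(2S,3S)-2,3-bis[4-(benzyloxy)benzyl]butanedioyl}bis[4-(propan-2-yl)-1,3-oxazolidin-2-one], via lithium Z-enolate 5 (not isolated)
Conditions: LiN(iPr)2 (1.1 equiv per imide), THF, −78 °C; then CuCl2 (1.2 equiv per imide), THF/DMF, −78 → 0 °C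
Reagents that add atoms: a second molecule of imide 4, O=C(CCc1ccc(OCc2ccccc2)cc1)N1C(=O)OC[C@H]1C(C)C
Why: Oxidative enolate homocoupling, a known reaction of 3-arylpropanoyl oxazolidinones: two molecules of 4 are deprotonated to the chelated Z-enolate 5, divalent copper oxidises each enolate, and the two α-carbons join with loss of one hydrogen from each half. Each carbon bonds on the face away from the isopropyl group, which for the (R)-auxiliary should give the C2-symmetric (2S,3S) dimer.

Step 3
Reactants: 6 (4R,4'R)-3,3'-{(2S,3S)-2,3-bis[4-(benzyloxy)benzyl]butanedioyl}bis[4-(propan-2-yl)-1,3-oxazolidin-2-one]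
Product: 8 (2S,3S)-2,3-bis[4-(benzyloxy)benzyl]butanedioic acid, via bis(peroxy acid) 7 (not isolated)
Conditions: LiOH, H2O2, THF/H2O, 0 °C; then aq. Na2SO3; then HCl
Reagents that add atoms: hydrogen peroxide, OO
Why: Hydroperoxide cleavage of the two imides at the exocyclic carbonyl, followed by sulfite reduction of the peracid. The hydroperoxide anion is nucleophilic but weakly basic, so the α-centres should not enolise, and auxiliary 2 is recovered.

Step 4
Reactants: 8 (2S,3S)-2,3-bis[4-(benzyloxy)benzyl]butanedioic acid
Product: 9 (3S,4S)-3,4-bis[4-(benzyloxy)benzyl]oxolane-2,5-dione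
Conditions: Ac2O, 80 °C; evaporation
Reagents that add atoms: none
Why: Cyclodehydration of a succinic acid to its anhydride. The trans-disubstituted five-membered anhydride is the more stable isomer, so the (S,S) configuration should be retained.

Step 5
Reactants: 10 1,3,5-tris(benzyloxy)benzene
Product: 11 2-bromo-1,3,5-tris(benzyloxy)benzene
Conditions: NBS (1.0 equiv), CH2Cl2, −20 → 0 °C
Reagents that add atoms: N-bromosuccinimide, O=C1CCC(=O)N1Br
Why: Electrophilic aromatic bromination of a very electron-rich arene whose three free positions are equivalent; one equivalent of reagent should stop at the monobromide.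

Step 6
Reactants: 11 2-bromo-1,3,5-tris(benzyloxy)benzene; 9 (3S,4S)-3,4-bis[4-(benzyloxy)benzyl]oxolane-2,5-dione
Product: 13 (2S,3S)-2,3-bis[4-(benzyloxy)benzyl]-4-oxo-4-[2,4,6-tris(benzyloxy)phenyl]butanoic acid, via [2,4,6-tris(benzyloxy)phenyl]lithium 12 (not isolated)
Conditions: 11, n-BuLi, THF, −78 °C; then added to 9, THF, −78 → −40 °C; aq. HCl
Reagents that add atoms: none
Why: Bromine–lithium exchange, then acyl substitution on a cyclic anhydride. The two carbonyls of 9 are homotopic, so only one keto acid can form. The lithium carboxylate and the di-ortho-substituted aryl ketone should resist a second addition.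

Step 7
Reactants: 13 (2S,3S)-2,3-bis[4-(benzyloxy)benzyl]-4-oxo-4-[2,4,6-tris(benzyloxy)phenyl]butanoic acid
Product: 14 S-phenyl (2S,3S)-2,3-bis[4-(benzyloxy)benzyl]-4-oxo-4-[2,4,6-tris(benzyloxy)phenyl]butanethioate
Conditions: PhSH, EDC·HCl, DMAP (cat.), CH2Cl2, 0 °C → rt
Reagents that add atoms: thiophenol, Sc1ccccc1
Why: Steglich-type thioesterification through the O-acylisourea under near-neutral conditions, which should leave both α-centres untouched.

Step 8
Reactants: 15 4-bromobenzene-1,3-diol
Product: 16 2,4-bis(benzyloxy)-1-bromobenzene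
Conditions: BnBr, K2CO3, DMF, rt → 50 °C
Reagents that add atoms: benzyl bromide, BrCc1ccccc1
Why: Williamson etherification of both phenols.

Step 9
Reactants: 16 2,4-bis(benzyloxy)-1-bromobenzene
Product: 19 [2,4-bis(benzyloxy)phenyl]boronic acid, via aryllithium 17 (not isolated), via lithium aryltriisopropoxyborate 18 (not isolated)
Conditions: n-BuLi, THF, −78 °C; B(OiPr)3, −78 °C → rt; aq. HCl
Reagents that add atoms: triisopropyl borate, CC(C)OB(OC(C)C)OC(C)C; water, O
Why: Bromine–lithium exchange, trapping with a borate ester and hydrolysis of the ate complex, the standard preparation of an arylboronic acid.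

Step 10
Reactants: 14 S-phenyl (2S,3S)-2,3-bis[4-(benzyloxy)benzyl]-4-oxo-4-[2,4,6-tris(benzyloxy)phenyl]butanethioate; 19 [2,4-bis(benzyloxy)phenyl]boronic acid
Product: 20 (2S,3S)-2,3-bis[4-(benzyloxy)benzyl]-1-[2,4-bis(benzyloxy)phenyl]-4-[2,4,6-tris(benzyloxy)phenyl]butane-1,4-dione
Conditions: Pd2(dba)3 (cat.), P(2-furyl)3, Cu(O2CC4H3S) (copper thiophene-2-carboxylate, 1.6 equiv), THF, 50 °C
Reagents that add atoms: none
Why: Liebeskind–Srogl coupling: zerovalent palladium inserts into the acyl–sulfur bond, the monovalent copper carboxylate takes up the thiolate and activates boron for transmetalation, and reductive elimination gives the ketone. No base is present, so the existing ketone and both α-centres should be safe.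

Step 11
Reactants: 20 (2S,3S)-2,3-bis[4-(benzyloxy)benzyl]-1-[2,4-bis(benzyloxy)phenyl]-4-[2,4,6-tris(benzyloxy)phenyl]butane-1,4-dione
Product: 22 (2S,3S)-2,3-bis[4-(benzyloxy)benzyl]-1-[4-(benzyloxy)-2-hydroxyphenyl]-4-[2,4-bis(benzyloxy)-6-hydroxyphenyl]butane-1,4-dione, via bis(dichloroboryl) ether 21 (not isolated)
Conditions: BCl3 (2.2 equiv), CH2Cl2, −78 °C; then H2O
Reagents that add atoms: none
Why: Chelation-directed dealkylation of aryl benzyl ethers ortho to a carbonyl group: the boron halide binds the ketone oxygen and is delivered to the neighbouring ether. The six-membered boron chelate then occupies the carbonyl, so one ortho ether per ketone should be cleaved and the non-chelated ethers left.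

Step 12
Reactants: 22 (2S,3S)-2,3-bis[4-(benzyloxy)benzyl]-1-[4-(benzyloxy)-2-hydroxyphenyl]-4-[2,4-bis(benzyloxy)-6-hydroxyphenyl]butane-1,4-dione
Product: 24 (2S,3R)-7-(benzyloxy)-2-[4-(benzyloxy)phenyl]-3-{(2S,3R)-5,7-bis(benzyloxy)-2-[4-(benzyloxy)phenyl]-4-oxo-3,4-dihydro-2H-chromen-3-yl}-2,3-dihydro-4H-chromen-4-one, via monocyclised flavanone 23 (not isolated)
Conditions: DDQ (2.3 equiv), 4 Å MS, 1,4-dioxane, 60 °C, dark
Reagents that add atoms: none
Why: DDQ forms a charge-transfer complex with each 4-benzyloxyphenyl ring and removes hydride from the adjacent CH2, giving a benzylic cation stabilised as a para-quinone-methide-type oxocarbenium ion paired with the hydroquinone anion. The chelated ortho-hydroxyl of the neighbouring aryl ketone adds to this cation and the proton passes to the hydroquinone anion, which forms O1–C2; the same sequence on the other half forms O1''–C2'' (the order is immaterial, 23 being drawn with the ring of the 7-benzyloxy half closed first). The closest known reaction type is the DDQ dehydrogenative cyclisation of 2-(3-arylpropyl)phenols to flavans and of 2'-hydroxydihydrochalcones to flavanones. Each ring closes in the 6-exo-trig mode, the phenol oxygen attacking the exocyclic cationic carbon. C2 and C2'' are controlled by the adjacent preset centres C3 and C3'': in the chair-like transition state the aryl group and the large C3 branch both lie equatorial, which should give the 2,3-trans (2S,3R) arrangement in each half, while the cis pathway suffers A(1,3) strain between the planar cation and the C3 branch. The step needs site selectivity for the two CH2 groups para to a benzyloxy donor over the five OCH2Ph groups, whose phenyl rings carry no such donor and whose oxygen lone pairs are engaged by their own arenes. It also needs oxygen capture to outrun loss of H3 (which would erase C3) and further dehydrogenation to a flavone; the hydrogen bond that holds each phenol beside its cation, the absence of base and the limited amount of oxidant and heat should secure this.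

Step 13
Reactants: 24 (2S,3R)-7-(benzyloxy)-2-[4-(benzyloxy)phenyl]-3-{(2S,3R)-5,7-bis(benzyloxy)-2-[4-(benzyloxy)phenyl]-4-oxo-3,4-dihydro-2H-chromen-3-yl}-2,3-dihydro-4H-chromen-4-one
Product: 25 (2S,3R)-3-[(2S,3R)-5,7-dihydroxy-2-(4-hydroxyphenyl)-4-oxo-3,4-dihydro-2H-chromen-3-yl]-7-hydroxy-2-(4-hydroxyphenyl)-2,3-dihydro-4H-chromen-4-one
Conditions: H2 (1 atm), 10% Pd/C, EtOAc/MeOH, rt
Reagents that add atoms: none
Why: Catalytic hydrogenolysis of five aryl benzyl ethers under neutral conditions. The primary ArO–CH2Ph bonds should cleave well before the secondary, ring-held C2–O1 bonds, and no stereocentre is involved.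

## Compound list

1 | 3-[4-(benzyloxy)phenyl]propanoic acid | O=C(O)CCc1ccc(OCc2ccccc2)cc1 | starting material
2 | (4R)-4-(propan-2-yl)-1,3-oxazolidin-2-one | CC(C)[C@@H]1COC(=O)N1 | starting material
3 | 3-[4-(benzyloxy)phenyl]propanoic 2,2-dimethylpropanoic anhydride | CC(C)(C)C(=O)OC(=O)CCc1ccc(OCc2ccccc2)cc1 | intermediate
4 | (4R)-3-{3-[4-(benzyloxy)phenyl]propanoyl}-4-(propan-2-yl)-1,3-oxazolidin-2-one | O=C(CCc1ccc(OCc2ccccc2)cc1)N1C(=O)OC[C@H]1C(C)C | intermediate
5 | lithium (1Z)-3-[4-(benzyloxy)phenyl]-1-[(4R)-2-oxo-4-(propan-2-yl)-1,3-oxazolidin-3-yl]prop-1-en-1-olate | [Li]O/C(=C\Cc1ccc(OCc2ccccc2)cc1)N1C(=O)OC[C@H]1C(C)C | intermediate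
6 | (4R,4'R)-3,3'-{(2S,3S)-2,3-bis[4-(benzyloxy)benzyl]butanedioyl}bis[4-(propan-2-yl)-1,3-oxazolidin-2-one] (dimer of two molecules of 4) | O=C([C@@H](Cc1ccc(OCc2ccccc2)cc1)[C@H](Cc1ccc(OCc2ccccc2)cc1)C(=O)N1C(=O)OC[C@H]1C(C)C)N1C(=O)OC[C@H]1C(C)C | intermediate
7 | (2S,3S)-2,3-bis[4-(benzyloxy)benzyl]butanediperoxoic acid | O=C(OO)[C@@H](Cc1ccc(OCc2ccccc2)cc1)[C@H](Cc1ccc(OCc2ccccc2)cc1)C(=O)OO | intermediate
8 | (2S,3S)-2,3-bis[4-(benzyloxy)benzyl]butanedioic acid | O=C(O)[C@@H](Cc1ccc(OCc2ccccc2)cc1)[C@H](Cc1ccc(OCc2ccccc2)cc1)C(=O)O | intermediate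
9 | (3S,4S)-3,4-bis[4-(benzyloxy)benzyl]oxolane-2,5-dione (trans anhydride) | O=C1OC(=O)[C@@H](Cc2ccc(OCc3ccccc3)cc2)[C@@H]1Cc1ccc(OCc2ccccc2)cc1 | intermediate
10 | 1,3,5-tris(benzyloxy)benzene | c1ccc(COc2cc(OCc3ccccc3)cc(OCc3ccccc3)c2)cc1 | starting material
11 | 2-bromo-1,3,5-tris(benzyloxy)benzene | Brc1c(OCc2ccccc2)cc(OCc2ccccc2)cc1OCc1ccccc1 | intermediate
12 | [2,4,6-tris(benzyloxy)phenyl]lithium | [Li]c1c(OCc2ccccc2)cc(OCc2ccccc2)cc1OCc1ccccc1 | intermediate
13 | (2S,3S)-2,3-bis[4-(benzyloxy)benzyl]-4-oxo-4-[2,4,6-tris(benzyloxy)phenyl]butanoic acid | O=C(O)[C@@H](Cc1ccc(OCc2ccccc2)cc1)[C@H](Cc1ccc(OCc2ccccc2)cc1)C(=O)c1c(OCc2ccccc2)cc(OCc2ccccc2)cc1OCc1ccccc1 | intermediate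
14 | S-phenyl (2S,3S)-2,3-bis[4-(benzyloxy)benzyl]-4-oxo-4-[2,4,6-tris(benzyloxy)phenyl]butanethioate | O=C(Sc1ccccc1)[C@@H](Cc1ccc(OCc2ccccc2)cc1)[C@H](Cc1ccc(OCc2ccccc2)cc1)C(=O)c1c(OCc2ccccc2)cc(OCc2ccccc2)cc1OCc1ccccc1 | intermediate
15 | 4-bromobenzene-1,3-diol (4-bromoresorcinol) | Oc1ccc(Br)c(O)c1 | starting material
16 | 2,4-bis(benzyloxy)-1-bromobenzene | Brc1ccc(OCc2ccccc2)cc1OCc1ccccc1 | intermediate
17 | [2,4-bis(benzyloxy)phenyl]lithium | [Li]c1ccc(OCc2ccccc2)cc1OCc1ccccc1 | intermediate
18 | lithium [2,4-bis(benzyloxy)phenyl]tris(propan-2-yloxy)borate | [Li+].CC(C)O[B-](OC(C)C)(OC(C)C)c1ccc(OCc2ccccc2)cc1OCc1ccccc1 | intermediate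
19 | [2,4-bis(benzyloxy)phenyl]boronic acid | OB(O)c1ccc(OCc2ccccc2)cc1OCc1ccccc1 | intermediate
20 | (2S,3S)-2,3-bis[4-(benzyloxy)benzyl]-1-[2,4-bis(benzyloxy)phenyl]-4-[2,4,6-tris(benzyloxy)phenyl]butane-1,4-dione | O=C(c1ccc(OCc2ccccc2)cc1OCc1ccccc1)[C@@H](Cc1ccc(OCc2ccccc2)cc1)[C@H](Cc1ccc(OCc2ccccc2)cc1)C(=O)c1c(OCc2ccccc2)cc(OCc2ccccc2)cc1OCc1ccccc1 | intermediate
21 | (2S,3S)-2,3-bis[4-(benzyloxy)benzyl]-1-{4-(benzyloxy)-2-[(dichloroboranyl)oxy]phenyl}-4-{2,4-bis(benzyloxy)-6-[(dichloroboranyl)oxy]phenyl}butane-1,4-dione | O=C(c1ccc(OCc2ccccc2)cc1OB(Cl)Cl)[C@@H](Cc1ccc(OCc2ccccc2)cc1)[C@H](Cc1ccc(OCc2ccccc2)cc1)C(=O)c1c(OB(Cl)Cl)cc(OCc2ccccc2)cc1OCc1ccccc1 | intermediate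
22 | (2S,3S)-2,3-bis[4-(benzyloxy)benzyl]-1-[4-(benzyloxy)-2-hydroxyphenyl]-4-[2,4-bis(benzyloxy)-6-hydroxyphenyl]butane-1,4-dione | O=C(c1ccc(OCc2ccccc2)cc1O)[C@@H](Cc1ccc(OCc2ccccc2)cc1)[C@H](Cc1ccc(OCc2ccccc2)cc1)C(=O)c1c(O)cc(OCc2ccccc2)cc1OCc1ccccc1 | intermediate
23 | (2S,3R)-7-(benzyloxy)-2-[4-(benzyloxy)phenyl]-3-{(2S)-3-[4-(benzyloxy)phenyl]-1-[2,4-bis(benzyloxy)-6-hydroxyphenyl]-1-oxopropan-2-yl}-2,3-dihydro-4H-chromen-4-one | O=C1c2ccc(OCc3ccccc3)cc2O[C@H](c2ccc(OCc3ccccc3)cc2)[C@H]1[C@H](Cc1ccc(OCc2ccccc2)cc1)C(=O)c1c(O)cc(OCc2ccccc2)cc1OCc1ccccc1 | intermediate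
24 | (2S,3R)-7-(benzyloxy)-2-[4-(benzyloxy)phenyl]-3-{(2S,3R)-5,7-bis(benzyloxy)-2-[4-(benzyloxy)phenyl]-4-oxo-3,4-dihydro-2H-chromen-3-yl}-2,3-dihydro-4H-chromen-4-one (penta-O-benzyl ether of the target) | O=C1c2ccc(OCc3ccccc3)cc2O[C@H](c2ccc(OCc3ccccc3)cc2)[C@H]1[C@H]1C(=O)c2c(OCc3ccccc3)cc(OCc3ccccc3)cc2O[C@@H]1c1ccc(OCc2ccccc2)cc1 | intermediate
25 | (2S,3R)-3-[(2S,3R)-5,7-dihydroxy-2-(4-hydroxyphenyl)-4-oxo-3,4-dihydro-2H-chromen-3-yl]-7-hydroxy-2-(4-hydroxyphenyl)-2,3-dihydro-4H-chromen-4-one | O=C1c2ccc(O)cc2O[C@H](c2ccc(O)cc2)[C@H]1[C@H]1C(=O)c2c(O)cc(O)cc2O[C@@H]1c1ccc(O)cc1 | target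

## Step count and risks

Total: 13 steps. Longest linear sequence: 10 steps (steps 1, 2, 3, 4, 6, 7, 10, 11, 12, 13) from 1. Step 5 and steps 8–9 are side branches. Step 2 is a dimerisation and consumes two molecules of 4 for each molecule of 6.

**Step 12 (key step).** Hydride abstraction from a CH2 group that sits next to an acyl-bearing carbon may be slow. At the temperature it needs, three processes compete: loss of H3 from the cation (which erases C3), capture of the cation by the distal carbonyl oxygen, and further dehydrogenation of the flavanone.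
Fallback: the rings are closed through para-quinone methides instead of through hydride abstraction. It sets out from 20. Hydrogenolysis of all six benzyl ethers (H2, Pd/C, THF/MeOH) should give the hexaphenol (2S,3S)-1-(2,4-dihydroxyphenyl)-2,3-bis(4-hydroxybenzyl)-4-(2,4,6-trihydroxyphenyl)butane-1,4-dione F1. Ag2O at room temperature should oxidise the two 4-hydroxybenzyl groups to the bis(para-quinone methide) (2S,3S)-1-(2,4-dihydroxyphenyl)-2,3-bis[(4-oxocyclohexa-2,5-dien-1-ylidene)methyl]-4-(2,4,6-trihydroxyphenyl)butane-1,4-dione F2, which is not isolated. The ortho-hydroxyls add to it in 1,6-fashion, forming the same O1–C2 and O1''–C2'' bonds. The fallback comes back to the route at 25 and bypasses steps 11–13.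

**Step 2.** Facial control may be lost if the coupling runs through free α-carbonyl radicals, which gives the meso dimer beside the (S,S) dimer. α-Chlorination by the copper salt may also compete.
Fallback: the central bond is built stepwise, setting out from 4. Auxiliary-controlled alkylation of the sodium enolate (NaN(SiMe3)2, tert-butyl bromoacetate, THF, −78 °C) should give (4R)-3-{(2S)-2-[4-(benzyloxy)benzyl]-4-tert-butoxy-4-oxobutanoyl}-4-(propan-2-yl)-1,3-oxazolidin-2-one F3. LiBH4 reduction of the imide then gives tert-butyl (3S)-3-[4-(benzyloxy)benzyl]-4-hydroxybutanoate F4, and acid-catalysed lactonisation (TsOH, toluene, 80 °C) gives (4S)-4-[4-(benzyloxy)benzyl]oxolan-2-one F5. Alkylation of its lithium enolate (LiN(SiMe3)2, 4-(benzyloxy)benzyl bromide, −78 °C) anti to the existing substituent gives the trans lactone (3S,4S)-3,4-bis[4-(benzyloxy)benzyl]oxolan-2-one F6. Addition of aryllithium 12 opens the lactone to (2S,3S)-2,3-bis[4-(benzyloxy)benzyl]-4-hydroxy-1-[2,4,6-tris(benzyloxy)phenyl]butan-1-one F7. Oxidation of the primary alcohol (TEMPO, PhI(OAc)2, MeCN/H2O) returns to the route at 13; steps 3, 4 and 6 are bypassed.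

**Step 6.** The hindered aryllithium may deprotonate the anhydride at its α-carbon (fragmentation, epimerisation) in place of adding, or a second addition to the new ketone may occur.
Fallback: it sets out from 9. Opening with N,O-dimethylhydroxylamine (hydrochloride, Et3N, CH2Cl2) gives a single amide acid because the carbonyls are homotopic: (2S,3S)-2,3-bis[4-(benzyloxy)benzyl]-4-[methoxy(methyl)amino]-4-oxobutanoic acid F8. After deprotonation of the acid, 12 adds to the N-methoxy-N-methylamide, and the chelated tetrahedral adduct releases the ketone only on acidic work-up. The fallback comes back at 13.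

**Step 10.** Transmetalation onto a crowded, α-branched acyl-palladium species may be slow, and the electron-rich boronic acid may protodeboronate first.
Fallback: polar addition replaces cross-coupling, setting out from 13. Amide formation (N,O-dimethylhydroxylamine hydrochloride, EDC·HCl, HOBt, N-methylmorpholine) gives (2S,3S)-2,3-bis[4-(benzyloxy)benzyl]-N-methoxy-N-methyl-4-oxo-4-[2,4,6-tris(benzyloxy)phenyl]butanamide F9. Aryllithium 17 (from 16, as in step 9) at −78 °C should add to the amide and not to the di-ortho-substituted ketone. The fallback comes back at 20. Its own risk is α-deprotonation of the ketone, which is why it is not the first choice.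

**Step 13.** Over-reduction is the danger: hydrogenolysis of the benzylic C2–O1 ring bonds or reduction of the ketones before the last benzyl ether has gone.
Fallback: non-reductive Lewis-acid dealkylation, setting out from 24. BCl3 with pentamethylbenzene as cation scavenger (CH2Cl2, −78 °C) should remove the five benzyl groups and leave the C2–O1 bonds. It comes back at 25 and makes no new compound (F0).

## Further compounds

F1 | step 12 | (2S,3S)-1-(2,4-dihydroxyphenyl)-2,3-bis(4-hydroxybenzyl)-4-(2,4,6-trihydroxyphenyl)butane-1,4-dione | O=C(c1ccc(O)cc1O)[C@@H](Cc1ccc(O)cc1)[C@H](Cc1ccc(O)cc1)C(=O)c1c(O)cc(O)cc1O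
F2 | step 12 | (2S,3S)-1-(2,4-dihydroxyphenyl)-2,3-bis[(4-oxocyclohexa-2,5-dien-1-ylidene)methyl]-4-(2,4,6-trihydroxyphenyl)butane-1,4-dione | O=C(c1ccc(O)cc1O)[C@@H](C=C1C=CC(=O)C=C1)[C@H](C=C1C=CC(=O)C=C1)C(=O)c1c(O)cc(O)cc1O
F3 | step 2 | (4R)-3-{(2S)-2-[4-(benzyloxy)benzyl]-4-tert-butoxy-4-oxobutanoyl}-4-(propan-2-yl)-1,3-oxazolidin-2-one | CC(C)(C)OC(=O)C[C@H](Cc1ccc(OCc2ccccc2)cc1)C(=O)N1C(=O)OC[C@H]1C(C)C
F4 | step 2 | tert-butyl (3S)-3-[4-(benzyloxy)benzyl]-4-hydroxybutanoate | CC(C)(C)OC(=O)C[C@H](Cc1ccc(OCc2ccccc2)cc1)CO
F5 | step 2 | (4S)-4-[4-(benzyloxy)benzyl]oxolan-2-one | O=C1C[C@H](Cc2ccc(OCc3ccccc3)cc2)CO1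
F6 | step 2 | (3S,4S)-3,4-bis[4-(benzyloxy)benzyl]oxolan-2-one | O=C1OC[C@@H](Cc2ccc(OCc3ccccc3)cc2)[C@@H]1Cc1ccc(OCc2ccccc2)cc1
F7 | step 2 | (2S,3S)-2,3-bis[4-(benzyloxy)benzyl]-4-hydroxy-1-[2,4,6-tris(benzyloxy)phenyl]butan-1-one | OC[C@@H](Cc1ccc(OCc2ccccc2)cc1)[C@H](Cc1ccc(OCc2ccccc2)cc1)C(=O)c1c(OCc2ccccc2)cc(OCc2ccccc2)cc1OCc1ccccc1
F8 | step 6 | (2S,3S)-2,3-bis[4-(benzyloxy)benzyl]-4-[methoxy(methyl)amino]-4-oxobutanoic acid | O=C(O)[C@@H](Cc1ccc(OCc2ccccc2)cc1)[C@H](Cc1ccc(OCc2ccccc2)cc1)C(=O)N(C)OC
F9 | step 10 | (2S,3S)-2,3-bis[4-(benzyloxy)benzyl]-N-methoxy-N-methyl-4-oxo-4-[2,4,6-tris(benzyloxy)phenyl]butanamide | O=C(N(C)OC)[C@@H](Cc1ccc(OCc2ccccc2)cc1)[C@H](Cc1ccc(OCc2ccccc2)cc1)C(=O)c1c(OCc2ccccc2)cc(OCc2ccccc2)cc1OCc1ccccc1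
F0 | step 13 | none | none
A1 | alternative 1 | (1S,2S,5S,6S)-2,6-bis(4-hydroxyphenyl)-3,7-dioxabicyclo[3.3.0]octane-4,8-dione | O=C1O[C@H](c3ccc(O)cc3)[C@H]2C(=O)O[C@H](c3ccc(O)cc3)[C@@H]12
A2 | alternative 1 | (2E)-3-(4-hydroxyphenyl)prop-2-enoic acid (p-coumaric acid) | O=C(O)/C=C/c1ccc(O)cc1
A3 | alternative 2 | furan-bridged bis(4H-chromene): the 2,5-diarylfuran A4 with each furan β-carbon tied to the neighbouring phenol oxygen through a CH[4-(benzyloxy)phenyl] bridge, configuration as drawn | [C@H]1(c2ccc(OCc3ccccc3)cc2)Oc2cc(OCc3ccccc3)ccc2-c2oc3-c4c(OCc5ccccc5)cc(OCc5ccccc5)cc4O[C@H](c4ccc(OCc5ccccc5)cc4)c3c12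
A4 | alternative 2 | 2-[4-(benzyloxy)-2-hydroxyphenyl]-5-[2,4-bis(benzyloxy)-6-hydroxyphenyl]furan | Oc1cc(OCc2ccccc2)ccc1-c1ccc(-c2c(O)cc(OCc3ccccc3)cc2OCc2ccccc2)o1
A5 | alternative 2 | 4-(benzyloxy)benzaldehyde | O=Cc1ccc(OCc2ccccc2)cc1
A6 | alternative 3 | (2R,3R)-2,3-bis{(S)-[4-(benzyloxy)phenyl](hydroxy)methyl}-1-[4-(benzyloxy)-2-fluorophenyl]-4-[2,4-bis(benzyloxy)-6-fluorophenyl]butane-1,4-dione | O=C(c1ccc(OCc2ccccc2)cc1F)[C@@H]([C@H](O)c1ccc(OCc2ccccc2)cc1)[C@H]([C@H](O)c1ccc(OCc2ccccc2)cc1)C(=O)c1c(F)cc(OCc2ccccc2)cc1OCc1ccccc1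
A7 | alternative 3 | (1Z,3Z)-1-[4-(benzyloxy)-2-fluorophenyl]-4-[2,4-bis(benzyloxy)-6-fluorophenyl]-1,4-bis(trimethylsilyloxy)buta-1,3-diene | C[Si](C)(C)O/C(c1ccc(OCc2ccccc2)cc1F)=C\C=C(\c1c(F)cc(OCc2ccccc2)cc1OCc1ccccc1)O[Si](C)(C)C
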